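## Retrosynthetic overview
1. Gancaonin G ⇐ a racemic 3-hydroxyisoflavanone, by loss of water across C2–C3 and of a 4'-acetyl group (base-triggered, through a p-quinone methide).
2. 3-Hydroxyisoflavanone ⇐ C3–C4 bond. The A-ring aldehyde carbon becomes an acyl anion (Breslow enaminol) and attacks the B-ring aryl ketone carbon of a phenacyl aryl ether, so two carbonyl carbons are joined.
3. Phenacyl ether ⇐ O1–C2 bond, by site-selective O-alkylation of 2,6-dihydroxy-4-methoxy-3-prenylbenzaldehyde with 4-acetoxyphenacyl bromide. This step decides 6- versus 8-prenyl.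
4. A-ring aldehyde ⇐ 2,4,6-trihydroxybenzaldehyde, by C-prenylation (C3 = C5 by symmetry) and then 4-O-methylation.
5. Rings A and B are bought. Ring C is the only ring made: it is closed in step 5 and made aromatic in step 6.

Assumption: gancaonin G has no stereocentre and no stereogenic double bond, so no enantiocontrol is needed. The only stereocentre that appears on the way (C-3 of 9 and 10) is racemic and is erased in step 6.

## Route

Step 1
Reactants: 1 2,4,6-trihydroxybenzaldehyde; 2 prenyl bromide (1-bromo-3-methylbut-2-ene)
Product: 3 2,4,6-trihydroxy-3-(3-methylbut-2-enyl)benzaldehyde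
Conditions: KOH (1.0 equiv), H2O, 0 °C → rt, 2 (0.9 equiv) added slowly; then 1 M HCl
Reagents that add atoms: none
Why: This is C-allylation of an ambident phloroglucinol-type phenolate, favoured because water solvates the oxygens and steers the soft allylic bromide to carbon; C3 and C5 are equivalent, so only one mono-C-prenyl isomer can form, and a slight excess of 1 limits diprenylation.

Step 2
Reactants: 3 2,4,6-trihydroxy-3-(3-methylbut-2-enyl)benzaldehyde
Product: 4 2,6-dihydroxy-4-methoxy-3-(3-methylbut-2-enyl)benzaldehyde
Conditions: MeI (1.05 equiv), K2CO3 (1.0 equiv), acetone, rt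
Reagents that add atoms: methyl iodide, CI
Why: In this Williamson etherification with one equivalent of base, the 4-OH (para to CHO) is the most acidic hydroxyl and the only one that never chelates, so it is methylated first while the two ortho hydroxyls are held back by hydrogen bonding to the aldehyde.

Step 3
Reactants: 5 4'-acetoxyacetophenone
Product: 6 4-(2-bromoacetyl)phenyl acetate (4-acetoxyphenacyl bromide)
Conditions: Br2 (1.0 equiv), AcOH, 15–20 °C
Reagents that add atoms: bromine, BrBr
Why: This is acid-catalysed α-bromination of the ketone through its enol; the acyl- and acetoxy-substituted ring is too deactivated for ring bromination, and the aryl acetate is stable in acetic acid.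

Step 4
Reactants: 4 2,6-dihydroxy-4-methoxy-3-(3-methylbut-2-enyl)benzaldehyde; 6 4-(2-bromoacetyl)phenyl acetate
Product: 7 4-{2-[2-formyl-3-hydroxy-5-methoxy-4-(3-methylbut-2-enyl)phenoxy]acetyl}phenyl acetate
Conditions: K2CO3 (1.05 equiv), acetone, 0 °C → rt
Reagents that add atoms: none
Why: This is a Williamson SN2 reaction on a very reactive phenacyl bromide; the 6-OH next to H-5 reacts, whereas the 2-OH is wedged between CHO and prenyl and keeps the chelate (as in partial alkylation of 3-alkylphloroacylphenones), the remaining OH then resists a second alkylation, weak base at rt avoids Rap–Stoermer benzofuran closure and acetate loss, and the site is confirmed by an NOE between OCH2 and H-5.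

Step 5
Reactants: 7 4-{2-[2-formyl-3-hydroxy-5-methoxy-4-(3-methylbut-2-enyl)phenoxy]acetyl}phenyl acetate
Product: 9 rac-4-[3,5-dihydroxy-7-methoxy-6-(3-methylbut-2-enyl)-4-oxochroman-3-yl]phenyl acetate, via Breslow enaminol 8 (not isolated)
Conditions: 2-(pentafluorophenyl)-6,7-dihydro-5H-pyrrolo[2,1-c][1,2,4]triazol-2-ium BF4 (20 mol %), Et3N (50 mol %), toluene (0.05 M), Ar, rt → 40 °C
Reagents that add atoms: none
Why: This is an NHC-catalysed intramolecular crossed aldehyde–ketone benzoin cyclisation, in which the carbene adds to the hydrogen-bond-activated ortho-oxygenated CHO, the neighbouring OH shuttles the proton to give 8 (acyl anion at the future C-4), and 8 closes 6-exo onto the activated aryl ketone carbon; the acidic N-C6F5 azolium works with Et3N, which is too weak to enolise the phenacyl ether, and the new C-3 stereocentre forms as the racemate and is erased in step 6.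

Step 6
Reactants: 9 rac-4-[3,5-dihydroxy-7-methoxy-6-(3-methylbut-2-enyl)-4-oxochroman-3-yl]phenyl acetate
Product: 12 gancaonin G, via triacetate 10 (not isolated), via p-quinone methide 11 (not isolated)
Conditions: Ac2O (6 equiv), DMAP (0.3 equiv), pyridine, 40 °C; evaporate; K2CO3 (4 equiv), MeOH–THF 1:1, 0 °C → rt; aq. NH4Cl
Reagents that add atoms: acetic anhydride, CC(=O)OC(C)=O (its acetyl groups sit in 10 only and are gone again in 12)
Why: Proposed new method: exhaustive DMAP-catalysed acetylation makes the tertiary benzylic 3-OH a leaving group, and methanolysis of the much more labile aryl acetates then frees the 4'-phenoxide, which expels the 3-acetate by 1,6-elimination to 11, whose acidified C-2 proton is lost to give the aromatic chromone, all without acid so that the 6-prenyl/5-OH pair does not cyclise to a chroman; the closest known reaction types are the base-triggered 1,6-elimination of 4-acyloxybenzyl esters (self-immolative linkers) and the acid dehydration of 3-hydroxyisoflavanones.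

## Compound list
1 | 2,4,6-trihydroxybenzaldehyde | O=Cc1c(O)cc(O)cc1O | starting material
2 | prenyl bromide | CC(C)=CCBr | starting material
3 | 2,4,6-trihydroxy-3-(3-methylbut-2-enyl)benzaldehyde | O=Cc1c(O)cc(O)c(CC=C(C)C)c1O | intermediate
4 | 2,6-dihydroxy-4-methoxy-3-(3-methylbut-2-enyl)benzaldehyde | COc1cc(O)c(C=O)c(O)c1CC=C(C)C | intermediate
5 | 4'-acetoxyacetophenone | CC(=O)Oc1ccc(cc1)C(C)=O | starting material
6 | 4-(2-bromoacetyl)phenyl acetate | CC(=O)Oc1ccc(cc1)C(=O)CBr | intermediate
7 | keto-aldehyde (phenacyl aryl ether) | CC(=O)Oc1ccc(cc1)C(=O)COc1cc(OC)c(CC=C(C)C)c(O)c1C=O | intermediate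
8 | Breslow enaminol of 7 (catalyst-bound acyl anion equivalent, not isolated) | CC(=O)Oc1ccc(cc1)C(=O)COc1cc(OC)c(CC=C(C)C)c(O)c1C(O)=C1N(c2c(F)c(F)c(F)c(F)c2F)N=C2CCCN12 | intermediate
9 | rac-3-hydroxyisoflavanone 4'-acetate | CC(=O)Oc1ccc(cc1)C1(O)COc2cc(OC)c(CC=C(C)C)c(O)c2C1=O | intermediate
10 | rac-3,5,4'-triacetate of the 3-hydroxyisoflavanone (not isolated) | CC(=O)Oc1ccc(cc1)C1(OC(C)=O)COc2cc(OC)c(CC=C(C)C)c(OC(C)=O)c2C1=O | intermediate
11 | p-quinone methide: 5-hydroxy-7-methoxy-3-(4-oxocyclohexa-2,5-dienylidene)-6-prenylchroman-4-one (not isolated) | COc1cc2OCC(=C3C=CC(=O)C=C3)C(=O)c2c(O)c1CC=C(C)C | intermediate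
12 | gancaonin G (achiral) | COc1cc2occ(-c3ccc(O)cc3)c(=O)c2c(O)c1CC=C(C)C | target

## Count and risks
Total steps: 6. Longest linear sequence: 5 (steps 1, 2, 4, 5, 6).

**Step 5 (highest risk).** The aldehyde is electron-rich and flanked by two oxygen substituents, so 8 may form slowly. The free phenol also buffers the base, and any enolisation leads to the 2-aroylbenzofuran. The fallback sets out from 4 and 6 (replacing steps 4 and 5) and comes back at 9. It makes the ketone carbon, not the aldehyde carbon, the nucleophile.
- 6 is condensed with TsNHNH2 (MeOH, 0 °C) to the α-bromo tosylhydrazone F1.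
- K2CO3 in THF converts this into the azoalkene F2, to which the 6-OH of 4 adds in a conjugate sense to give the α-aryloxy tosylhydrazone F3. Its ketone is masked, so no benzofuran can form.
- Cs2CO3 in dioxane at 100 °C (Bamford–Stevens) releases the aryl diazoalkane F4, whose carbon attacks the chelated aldehyde.
- A 1,2-hydride shift with loss of N2 (formyl C–H insertion) gives the racemic isoflavanone F5.
- KHMDS (2.2 equiv) and 2-(phenylsulfonyl)-3-phenyloxaziridine at −78 °C hydroxylate C-3 and deliver 9.

**Step 6.** The hindered tertiary OH may resist acetylation, and methanol may add to 11 faster than C-2 loses its proton. The fallback sets out from 9 and comes back at 12. It gives up the phenoxide trigger, eliminates first on the still protected compound, and deprotects afterwards.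
- Burgess' inner salt (2.5 equiv, THF, 50 °C) sulfamoylates the tertiary OH.
- A concerted syn (Ei) elimination with one C-2 hydrogen gives 4'-O-acetylgancaonin G F6, which is isolated.
- K2CO3/MeOH at 0 °C then removes the acetate to give 12.

**Step 1.** O-prenylation, 3,5-di- and 3,3-diprenylation can push the yield of 3 very low. The fallback sets out from 1 and 2 and comes back at 4, bypassing 3 and step 2. It replaces direct C-alkylation by O-alkylation followed by sigmatropic transfer.
- 1 is first methylated at its unhindered 4-OH (MeI, K2CO3, acetone) to the symmetric 2,6-dihydroxy-4-methoxybenzaldehyde F7.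
- Mono-O-prenylation with 2 (K2CO3, acetone; the second OH stays chelated) gives the prenyl ether F8.
- Heating in N,N-diethylaniline at 200 °C starts a tandem para-Claisen–Cope sequence. The [3,3] shift to the free ortho carbon gives the ortho-dienone F9, which carries a reverse prenyl group.
- The Cope shift passes it on as a normal prenyl group to the para carbon (para-dienone F10), which tautomerises to 4.

## Further compounds
F1 | step 5 | 4-[2-bromo-1-(2-tosylhydrazinylidene)ethyl]phenyl acetate | CC(=O)Oc1ccc(cc1)C(CBr)=NNS(=O)(=O)c1ccc(C)cc1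
F2 | step 5 | 4-[1-(tosyldiazenyl)vinyl]phenyl acetate (azoalkene, in situ) | CC(=O)Oc1ccc(cc1)C(=C)N=NS(=O)(=O)c1ccc(C)cc1
F3 | step 5 | tosylhydrazone of keto-aldehyde 7 at the ketone carbon | CC(=O)Oc1ccc(cc1)C(COc1cc(OC)c(CC=C(C)C)c(O)c1C=O)=NNS(=O)(=O)c1ccc(C)cc1
F4 | step 5 | aryl diazoalkane from F3 (in situ) | CC(=O)Oc1ccc(cc1)C(=[N+]=[N-])COc1cc(OC)c(CC=C(C)C)c(O)c1C=O
F5 | step 5 | rac-4-[5-hydroxy-7-methoxy-6-(3-methylbut-2-enyl)-4-oxochroman-3-yl]phenyl acetate (isoflavanone) | CC(=O)Oc1ccc(cc1)C1COc2cc(OC)c(CC=C(C)C)c(O)c2C1=O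
F6 | step 6 | 4'-O-acetylgancaonin G | COc1cc2occ(-c3ccc(OC(C)=O)cc3)c(=O)c2c(O)c1CC=C(C)C
F7 | step 1 | 2,6-dihydroxy-4-methoxybenzaldehyde | COc1cc(O)c(C=O)c(O)c1
F8 | step 1 | 2-hydroxy-4-methoxy-6-(3-methylbut-2-enyloxy)benzaldehyde | COc1cc(O)c(C=O)c(OCC=C(C)C)c1
F9 | step 1 | rac-ortho-dienone with 1,1-dimethylallyl group (in situ) | O=CC1=C(O)C=C(OC)C(C(C)(C)C=C)C1=O
F10 | step 1 | rac-para-dienone with prenyl group (in situ) | O=CC1=C(O)C(CC=C(C)C)C(OC)=CC1=O
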